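**Strategy.** The fused core is read as a masked 1,3-diyne: in ring B (dihydrofuran) the enol-ether pair C3a=C7a–O1 and in ring A (pyranone) the pair C7=C6–O5 each correspond to an alkyne that has taken up an oxygen nucleophile, and the C4 carbonyl between C3a and O5 is one molecule of CO. Cutting O1–C7a, C3a–C4 and O5–C6 thus gives the anti diynol 17, whose C1 hydroxyl becomes O1. One palladium-catalysed sequence (oxypalladation, CO insertion, hydrolysis, lactonisation) should close both rings, deliver furopyranone 19 with its styryl arm, and turn the anti diad into the trans C2/C3 pair. Diynol 17 bears five silyl ethers and comes from three fragments.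

Key step: step 11

Remark: C3 changes its CIP label from S (CH2O-substituted 19, 20) to R (acyl- or pyranonyl-substituted 21–29) through substituent priorities only; no bond at C3 is broken after step 6.

Abbreviations: TBS = tert-butyldimethylsilyl; TMS = trimethylsilyl; Ar = 3,4-bis[(tert-butyldimethylsilyl)oxy]phenyl.

**Route**

Step 1
Reactants: 1 3,4-dihydroxybenzaldehyde
Product: 2 3,4-bis[(tert-butyldimethylsilyl)oxy]benzaldehyde
Conditions: TBSCl (2.4 equiv), imidazole (5 equiv), DMF, rt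
Reagents that add atoms: tert-butyldimethylsilyl chloride, CC(C)(C)[Si](C)(C)Cl
Why: Imidazole-promoted O-silylation of both phenols gives aryl silyl ethers that should survive the organometallic, oxidative and thermal steps and leave under bifluoride at the end.

Step 2
Reactants: 3 [(tert-butyldimethylsilyl)oxy]acetaldehyde; 4 ethynyltrimethylsilane
Product: 6 rac-1-[(tert-butyldimethylsilyl)oxy]-4-(trimethylsilyl)but-3-yn-2-ol, via lithium (trimethylsilyl)acetylide 5 (not isolated)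
Conditions: 4, n-BuLi, THF, −78 °C; then 3, −78 °C; H2O quench
Reagents that add atoms: none
Why: 1,2-Addition of a lithium acetylide to an aldehyde gives the propargylic alcohol, whose carbinol centre is racemic and is erased by oxidation in step 3.

Step 3
Reactants: 6 rac-1-[(tert-butyldimethylsilyl)oxy]-4-(trimethylsilyl)but-3-yn-2-ol
Product: 7 1-[(tert-butyldimethylsilyl)oxy]-4-(trimethylsilyl)but-3-yn-2-one
Conditions: Dess–Martin periodinane, CH2Cl2, 0 °C to rt
Reagents that add atoms: none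
Why: Dess–Martin oxidation of a propargylic alcohol to the ynone runs under neutral, non-aqueous conditions that should spare both silyl groups.

Step 4
Reactants: 7 1-[(tert-butyldimethylsilyl)oxy]-4-(trimethylsilyl)but-3-yn-2-one
Product: 8 (2R)-1-[(tert-butyldimethylsilyl)oxy]-4-(trimethylsilyl)but-3-yn-2-ol
Conditions: Ru[(S,S)-TsDPEN](p-cymene) (1 mol%), i-PrOH, rt
Reagents that add atoms: none
Why: Noyori asymmetric transfer hydrogenation of an ynone, in which the alkynyl group takes the place of the aryl group of an aryl ketone, so the (S,S) catalyst should deliver hydride to the face giving the alcohol drawn (labelled R only because CH2OSi outranks the alkynyl carbon).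

Step 5
Reactants: 8 (2R)-1-[(tert-butyldimethylsilyl)oxy]-4-(trimethylsilyl)but-3-yn-2-ol
Product: 9 (2R)-1-[(tert-butyldimethylsilyl)oxy]-4-(trimethylsilyl)but-3-yn-2-yl methanesulfonate
Conditions: MsCl, Et3N, CH2Cl2, −40 °C
Reagents that add atoms: methanesulfonyl chloride, CS(=O)(=O)Cl
Why: O-Sulfonylation leaves the C–O bond and hence the configuration untouched and installs the leaving group for the propargyl-to-allenyl umpolung.

Step 6
Reactants: 9 (2R)-1-[(tert-butyldimethylsilyl)oxy]-4-(trimethylsilyl)but-3-yn-2-yl methanesulfonate; 2 3,4-bis[(tert-butyldimethylsilyl)oxy]benzaldehyde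
Product: 11 (1R,2S)-1-Ar-2-{[(tert-butyldimethylsilyl)oxy]methyl}-4-(trimethylsilyl)but-3-yn-1-ol (anti), via allenylzinc reagent 10 (not isolated)
Conditions: Pd(OAc)2 (5 mol%), PPh3 (5 mol%), Et2Zn (3 equiv), THF, −78 to −20 °C; aqueous work-up
Reagents that add atoms: none
Why: Marshall propargylation, in which zerovalent palladium displaces the mesylate anti (SN2′), exchange with Et2Zn gives the (M)-allenylzinc 10, and its syn SE2′ addition to 2 through a cyclic six-membered transition state inverts the former propargylic carbon (setting C2 as S) while the aryl group turns away from the CH2OSi substituent, which should set the anti (1R) carbinol.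

Step 7
Reactants: 11 (1R,2S)-1-Ar-2-{[(tert-butyldimethylsilyl)oxy]methyl}-4-(trimethylsilyl)but-3-yn-1-ol
Product: 12 (1R,2S)-4-bromo-1-Ar-2-{[(tert-butyldimethylsilyl)oxy]methyl}but-3-yn-1-ol
Conditions: NBS (1.2 equiv), AgNO3 (10 mol%), acetone, rt, dark
Reagents that add atoms: N-bromosuccinimide, O=C1CCC(=O)N1Br
Why: Silver-catalysed bromodesilylation of an alkynylsilane gives the 1-bromoalkyne directly under neutral conditions, so no basic C-desilylation that would endanger the aryl silyl ethers is needed.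

Step 8
Reactants: 2 3,4-bis[(tert-butyldimethylsilyl)oxy]benzaldehyde
Product: 13 (E)-1,2-bis[(tert-butyldimethylsilyl)oxy]-4-(2-iodoethenyl)benzene
Conditions: CrCl2 (6 equiv), CHI3 (2 equiv), THF/1,4-dioxane, 0 °C to rt
Reagents that add atoms: iodoform, IC(I)I
Why: Takai olefination, in which the geminal dichromium species adds to the aryl aldehyde and elimination with the bulky chromium groups anti should give the (E)-iodoalkene.

Step 9
Reactants: 13 (E)-1,2-bis[(tert-butyldimethylsilyl)oxy]-4-(2-iodoethenyl)benzene; 14 ethynylmagnesium bromide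
Product: 16 (E)-4-(but-1-en-3-yn-1-yl)-1,2-bis[(tert-butyldimethylsilyl)oxy]benzene, via ethynylzinc bromide 15 (not isolated)
Conditions: 14, ZnBr2, THF, 0 °C; then 13, Pd(PPh3)4 (5 mol%), rt
Reagents that add atoms: none
Why: Negishi coupling of an alkenyl iodide with ethynylzinc bromide proceeds with retention of alkene geometry and gives the terminal enyne without any desilylation step.

Step 10
Reactants: 12 (1R,2S)-4-bromo-1-Ar-2-{[(tert-butyldimethylsilyl)oxy]methyl}but-3-yn-1-ol; 16 (E)-4-(but-1-en-3-yn-1-yl)-1,2-bis[(tert-butyldimethylsilyl)oxy]benzene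
Product: 17 (1R,2S,7E)-1,8-di-Ar-2-{[(tert-butyldimethylsilyl)oxy]methyl}oct-7-ene-3,5-diyn-1-ol
Conditions: PdCl2(PPh3)2 (3 mol%), CuI (6 mol%), i-Pr2NH, THF, 0 °C to rt
Reagents that add atoms: none
Why: Cadiot–Chodkiewicz sp–sp coupling in its CuI/amine form with PdCl2(PPh3)2 as cocatalyst, in which the copper acetylide of 16 couples with bromoalkyne 12 while the free hydroxyl and the silyl ethers are inert to the anhydrous secondary amine.

Step 11
Reactants: 17 (1R,2S,7E)-1,8-di-Ar-2-{[(tert-butyldimethylsilyl)oxy]methyl}oct-7-ene-3,5-diyn-1-ol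
Product: 19 (2R,3S)-2-Ar-6-[(E)-2-Ar-ethenyl]-3-{[(tert-butyldimethylsilyl)oxy]methyl}-2,3-dihydro-4H-furo[3,2-c]pyran-4-one, via dihydrofuran-3-carboxylic acid 18 (not isolated)
Conditions: PdI2 (5 mol%), KI (50 mol%), CO/air (4:1, 20 atm), H2O (5 equiv), 1,4-dioxane, 80 °C; then vent, N2, 80 °C
Reagents that add atoms: carbon monoxide, [C-]#[O+]; water, O
Why: Proposed new method: PdI2 (divalent palladium) coordinates the alkyne next to the stereocentres, the C1 hydroxyl adds anti to its far carbon (5-endo-dig, ring B, O1–C7a), and the C3a vinylpalladium inserts CO and is hydrolysed by water to acid 18 while air re-oxidises zerovalent palladium through HI. After CO is vented, the same catalyst activates the second alkyne, the carboxyl oxygen adds to C6 (6-endo-dig, ring A, O5–C6), and protonolysis of the C7–palladium bond releases 19. The closest known reaction types are the PdI2/KI oxidative 5-endo heterocyclisation–alkoxycarbonylation of 3-yn-1-ol units to dihydrofuran- and furan-3-carboxylates and the metal-catalysed 6-endo lactonisation of (Z)-2-en-4-ynoic acids to 2-pyranones; their merger on a 1,3-diyne is not established. No stereocentre is created, and because the C1–O and C2–H bonds of 17 are never broken, the anti (1R,2S) diad should map onto the trans (2R,3S) ring substituents. The step needs attack on the proximal alkyne (only the 5-endo mode is open to a homopropargylic hydroxyl), CO capture at C3a but protonolysis at C7 (hence removal of CO before the second closure is driven to completion), and 6-endo rather than 5-exo lactonisation (favoured by the electron-rich styryl group, which stabilises positive charge at C6, and by the wide exocyclic angles of the five-membered ring, which hold the carboxyl oxygen away from C7).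

Step 12
Reactants: 19 (2R,3S)-2-Ar-6-[(E)-2-Ar-ethenyl]-3-{[(tert-butyldimethylsilyl)oxy]methyl}-2,3-dihydro-4H-furo[3,2-c]pyran-4-one
Product: 20 (2R,3S)-2-Ar-6-[(E)-2-Ar-ethenyl]-3-(hydroxymethyl)-2,3-dihydro-4H-furo[3,2-c]pyran-4-one
Conditions: CSA (0.2 equiv), MeOH/CH2Cl2 (1:1), 0 °C
Reagents that add atoms: none
Why: Acid-catalysed methanolysis should remove the primary alkyl silyl ether much faster than the four aryl silyl ethers, whose oxygen atoms are far less basic.

Step 13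
Reactants: 20 (2R,3S)-2-Ar-6-[(E)-2-Ar-ethenyl]-3-(hydroxymethyl)-2,3-dihydro-4H-furo[3,2-c]pyran-4-one
Product: 22 (2R,3R)-2-Ar-6-[(E)-2-Ar-ethenyl]-4-oxo-2,3-dihydro-4H-furo[3,2-c]pyran-3-carboxylic acid, via aldehyde 21 (not isolated)
Conditions: TEMPO (0.2 equiv), PhI(OAc)2 (2.5 equiv), MeCN/H2O (1:1), rt
Reagents that add atoms: water, O
Why: Oxoammonium (TEMPO) oxidation with PhI(OAc)2 as terminal oxidant takes the primary alcohol through the aldehyde hydrate to the acid near neutral pH, and any enolisation at C3 would only return the more stable trans isomer.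

Step 14
Reactants: 22 (2R,3R)-2-Ar-6-[(E)-2-Ar-ethenyl]-4-oxo-2,3-dihydro-4H-furo[3,2-c]pyran-3-carboxylic acid; 23 2,2,6-trimethyl-4H-1,3-dioxin-4-one
Product: 26 6-{2-[(2R,3R)-2-Ar-6-[(E)-2-Ar-ethenyl]-4-oxo-2,3-dihydro-4H-furo[3,2-c]pyran-3-yl]-2-oxoethyl}-2,2-dimethyl-4H-1,3-dioxin-4-one, via acid chloride 24 (not isolated), via lithium dienolate 25 (not isolated)
Conditions: 22, 1-chloro-N,N,2-trimethylprop-1-en-1-amine, CH2Cl2, 0 °C to rt; 23 (2.2 equiv), LiN(SiMe3)2 (2.2 equiv), THF, −78 °C; combine at −78 °C; AcOH quench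
Reagents that add atoms: none
Why: Claisen-type C-acylation of the dioxinone lithium dienolate at its terminal carbon by an acid chloride made under neutral conditions with the Ghosez reagent, the second equivalent of dienolate storing the product as its enolate.

Step 15
Reactants: 26 6-{2-[(2R,3R)-2-Ar-6-[(E)-2-Ar-ethenyl]-4-oxo-2,3-dihydro-4H-furo[3,2-c]pyran-3-yl]-2-oxoethyl}-2,2-dimethyl-4H-1,3-dioxin-4-one
Product: 28 (2R,3R)-2-Ar-6-[(E)-2-Ar-ethenyl]-3-(4-hydroxy-2-oxo-2H-pyran-6-yl)-2,3-dihydro-4H-furo[3,2-c]pyran-4-one, via acylketene 27 (not isolated)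
Conditions: toluene, 110 °C
Reagents that add atoms: none
Why: Thermal retro-[4+2] fragmentation of the dioxinone releases acetone and an acylketene, which the enol oxygen of the neighbouring ketone traps to form the 4-hydroxy-2-pyranone under neutral conditions.

Step 16
Reactants: 28 (2R,3R)-2-Ar-6-[(E)-2-Ar-ethenyl]-3-(4-hydroxy-2-oxo-2H-pyran-6-yl)-2,3-dihydro-4H-furo[3,2-c]pyran-4-one
Product: 29 (2R,3R)-2-(3,4-dihydroxyphenyl)-6-[(E)-2-(3,4-dihydroxyphenyl)ethenyl]-3-(4-hydroxy-2-oxo-2H-pyran-6-yl)-2,3-dihydro-4H-furo[3,2-c]pyran-4-one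
Conditions: KHF2 (10 equiv), MeOH/THF, rt
Reagents that add atoms: none
Why: Bifluoride cleaves aryl silyl ethers at room temperature in a mildly acidic medium, which should keep the free catechols from oxidising and leave both pyranones and the C2–O1 bond intact.

**Compound list**

1 | 3,4-dihydroxybenzaldehyde | O=Cc1ccc(O)c(O)c1 | starting material
2 | 3,4-bis[(tert-butyldimethylsilyl)oxy]benzaldehyde | O=Cc1ccc(O[Si](C)(C)C(C)(C)C)c(O[Si](C)(C)C(C)(C)C)c1 | intermediate
3 | [(tert-butyldimethylsilyl)oxy]acetaldehyde | CC(C)(C)[Si](C)(C)OCC=O | starting material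
4 | ethynyltrimethylsilane | C#C[Si](C)(C)C | starting material
5 | lithium (trimethylsilyl)acetylide | [Li]C#C[Si](C)(C)C | intermediate
6 | rac-1-[(tert-butyldimethylsilyl)oxy]-4-(trimethylsilyl)but-3-yn-2-ol | CC(C)(C)[Si](C)(C)OCC(O)C#C[Si](C)(C)C | intermediate
7 | 1-[(tert-butyldimethylsilyl)oxy]-4-(trimethylsilyl)but-3-yn-2-one | CC(C)(C)[Si](C)(C)OCC(=O)C#C[Si](C)(C)C | intermediate
8 | (2R)-1-[(tert-butyldimethylsilyl)oxy]-4-(trimethylsilyl)but-3-yn-2-ol | CC(C)(C)[Si](C)(C)OC[C@H](O)C#C[Si](C)(C)C | intermediate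
9 | (2R)-1-[(tert-butyldimethylsilyl)oxy]-4-(trimethylsilyl)but-3-yn-2-yl methanesulfonate | CC(C)(C)[Si](C)(C)OC[C@H](OS(C)(=O)=O)C#C[Si](C)(C)C | intermediate
10 | (M)-{4-[(tert-butyldimethylsilyl)oxy]-1-(trimethylsilyl)buta-1,2-dien-1-yl}(ethyl)zinc | [H]C(CO[Si](C)(C)C(C)(C)C)=[C@@]=C([Si](C)(C)C)[Zn]CC | intermediate
11 | (1R,2S)-1-Ar-2-{[(tert-butyldimethylsilyl)oxy]methyl}-4-(trimethylsilyl)but-3-yn-1-ol (anti) | CC(C)(C)[Si](C)(C)OC[C@@H]([C@@H](O)c1ccc(O[Si](C)(C)C(C)(C)C)c(O[Si](C)(C)C(C)(C)C)c1)C#C[Si](C)(C)C | intermediate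
12 | (1R,2S)-4-bromo-1-Ar-2-{[(tert-butyldimethylsilyl)oxy]methyl}but-3-yn-1-ol | CC(C)(C)[Si](C)(C)OC[C@@H]([C@@H](O)c1ccc(O[Si](C)(C)C(C)(C)C)c(O[Si](C)(C)C(C)(C)C)c1)C#CBr | intermediate
13 | (E)-1,2-bis[(tert-butyldimethylsilyl)oxy]-4-(2-iodoethenyl)benzene | I/C=C/c1ccc(O[Si](C)(C)C(C)(C)C)c(O[Si](C)(C)C(C)(C)C)c1 | intermediate
14 | ethynylmagnesium bromide | C#C[Mg]Br | starting material
15 | ethynylzinc bromide | C#C[Zn]Br | intermediate
16 | (E)-4-(but-1-en-3-yn-1-yl)-1,2-bis[(tert-butyldimethylsilyl)oxy]benzene | C#C/C=C/c1ccc(O[Si](C)(C)C(C)(C)C)c(O[Si](C)(C)C(C)(C)C)c1 | intermediate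
17 | (1R,2S,7E)-1,8-di-Ar-2-{[(tert-butyldimethylsilyl)oxy]methyl}oct-7-ene-3,5-diyn-1-ol (anti) | CC(C)(C)[Si](C)(C)OC[C@@H]([C@@H](O)c1ccc(O[Si](C)(C)C(C)(C)C)c(O[Si](C)(C)C(C)(C)C)c1)C#CC#C/C=C/c1ccc(O[Si](C)(C)C(C)(C)C)c(O[Si](C)(C)C(C)(C)C)c1 | intermediate
18 | (4S,5R)-5-Ar-2-[(E)-4-Ar-but-3-en-1-yn-1-yl]-4-{[(tert-butyldimethylsilyl)oxy]methyl}-4,5-dihydrofuran-3-carboxylic acid | CC(C)(C)[Si](C)(C)OC[C@@H]1C(C(=O)O)=C(C#C/C=C/c2ccc(O[Si](C)(C)C(C)(C)C)c(O[Si](C)(C)C(C)(C)C)c2)O[C@H]1c1ccc(O[Si](C)(C)C(C)(C)C)c(O[Si](C)(C)C(C)(C)C)c1 | intermediate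
19 | (2R,3S)-2-Ar-6-[(E)-2-Ar-ethenyl]-3-{[(tert-butyldimethylsilyl)oxy]methyl}-2,3-dihydro-4H-furo[3,2-c]pyran-4-one (trans) | CC(C)(C)[Si](C)(C)OC[C@@H]2c3c(cc(/C=C/c4ccc(O[Si](C)(C)C(C)(C)C)c(O[Si](C)(C)C(C)(C)C)c4)oc3=O)O[C@H]2c2ccc(O[Si](C)(C)C(C)(C)C)c(O[Si](C)(C)C(C)(C)C)c2 | intermediate
20 | (2R,3S)-2-Ar-6-[(E)-2-Ar-ethenyl]-3-(hydroxymethyl)-2,3-dihydro-4H-furo[3,2-c]pyran-4-one | OC[C@@H]2c3c(cc(/C=C/c4ccc(O[Si](C)(C)C(C)(C)C)c(O[Si](C)(C)C(C)(C)C)c4)oc3=O)O[C@H]2c2ccc(O[Si](C)(C)C(C)(C)C)c(O[Si](C)(C)C(C)(C)C)c2 | intermediate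
21 | (2R,3R)-2-Ar-6-[(E)-2-Ar-ethenyl]-4-oxo-2,3-dihydro-4H-furo[3,2-c]pyran-3-carbaldehyde | O=C[C@@H]2c3c(cc(/C=C/c4ccc(O[Si](C)(C)C(C)(C)C)c(O[Si](C)(C)C(C)(C)C)c4)oc3=O)O[C@H]2c2ccc(O[Si](C)(C)C(C)(C)C)c(O[Si](C)(C)C(C)(C)C)c2 | intermediate
22 | (2R,3R)-2-Ar-6-[(E)-2-Ar-ethenyl]-4-oxo-2,3-dihydro-4H-furo[3,2-c]pyran-3-carboxylic acid | O=C(O)[C@@H]2c3c(cc(/C=C/c4ccc(O[Si](C)(C)C(C)(C)C)c(O[Si](C)(C)C(C)(C)C)c4)oc3=O)O[C@H]2c2ccc(O[Si](C)(C)C(C)(C)C)c(O[Si](C)(C)C(C)(C)C)c2 | intermediate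
23 | 2,2,6-trimethyl-4H-1,3-dioxin-4-one | CC1=CC(=O)OC(C)(C)O1 | starting material
24 | (2R,3R)-2-Ar-6-[(E)-2-Ar-ethenyl]-4-oxo-2,3-dihydro-4H-furo[3,2-c]pyran-3-carbonyl chloride | O=C(Cl)[C@@H]2c3c(cc(/C=C/c4ccc(O[Si](C)(C)C(C)(C)C)c(O[Si](C)(C)C(C)(C)C)c4)oc3=O)O[C@H]2c2ccc(O[Si](C)(C)C(C)(C)C)c(O[Si](C)(C)C(C)(C)C)c2 | intermediate
25 | lithium 2,2-dimethyl-6-methylidene-6H-1,3-dioxin-4-olate | C=C1C=C(O[Li])OC(C)(C)O1 | intermediate
26 | 6-{2-[(2R,3R)-2-Ar-6-[(E)-2-Ar-ethenyl]-4-oxo-2,3-dihydro-4H-furo[3,2-c]pyran-3-yl]-2-oxoethyl}-2,2-dimethyl-4H-1,3-dioxin-4-one | CC1(C)OC(=O)C=C(CC(=O)[C@@H]2c3c(cc(/C=C/c4ccc(O[Si](C)(C)C(C)(C)C)c(O[Si](C)(C)C(C)(C)C)c4)oc3=O)O[C@H]2c2ccc(O[Si](C)(C)C(C)(C)C)c(O[Si](C)(C)C(C)(C)C)c2)O1 | intermediate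
27 | 5-[(2R,3R)-2-Ar-6-[(E)-2-Ar-ethenyl]-4-oxo-2,3-dihydro-4H-furo[3,2-c]pyran-3-yl]-3,5-dioxopent-1-en-1-one (acylketene) | O=C=CC(=O)CC(=O)[C@@H]2c3c(cc(/C=C/c4ccc(O[Si](C)(C)C(C)(C)C)c(O[Si](C)(C)C(C)(C)C)c4)oc3=O)O[C@H]2c2ccc(O[Si](C)(C)C(C)(C)C)c(O[Si](C)(C)C(C)(C)C)c2 | intermediate
28 | (2R,3R)-2-Ar-6-[(E)-2-Ar-ethenyl]-3-(4-hydroxy-2-oxo-2H-pyran-6-yl)-2,3-dihydro-4H-furo[3,2-c]pyran-4-one | O=c1cc(O)cc([C@@H]2c3c(cc(/C=C/c4ccc(O[Si](C)(C)C(C)(C)C)c(O[Si](C)(C)C(C)(C)C)c4)oc3=O)O[C@H]2c2ccc(O[Si](C)(C)C(C)(C)C)c(O[Si](C)(C)C(C)(C)C)c2)o1 | intermediate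
29 | (2R,3R)-2-(3,4-dihydroxyphenyl)-6-[(E)-2-(3,4-dihydroxyphenyl)ethenyl]-3-(4-hydroxy-2-oxo-2H-pyran-6-yl)-2,3-dihydro-4H-furo[3,2-c]pyran-4-one | O=c1cc(O)cc([C@@H]2c3c(cc(/C=C/c4ccc(O)c(O)c4)oc3=O)O[C@H]2c2ccc(O)c(O)c2)o1 | target

**Totals.** Total step count: 16. Longest linear sequence: 13 steps (steps 2–7 and 10–16, from compound 3).

**Steps most likely to fail**

Step 11. Four processes may intervene. The C3a–palladium bond may be protonated before CO inserts, giving plain cycloisomerisation. C7 may be carbonylated a second time if ring A closes while CO is still present. Lactonisation may go 5-exo instead of 6-endo. Acid may remove the primary silyl ether, or ionise the benzylic carbinol, before ring B closes. The fallback uses known reactions run as separate operations and sets out from 17. Oxidative 5-endo cyclisation–methoxycarbonylation (PdI2/KI, CO/air, MeOH, 60 °C) should give the methyl 4,5-dihydrofuran-3-carboxylate F1. Me3SnOH in 1,2-dichloroethane at 70 °C should cleave the methyl ester without touching silyl ethers and give acid 18, isolated this time. ZnBr2 (catalytic, THF, rt), a reagent known to steer (Z)-2-en-4-ynoic acids to 6-endo lactonisation, should then close ring A and bring the route back at 19.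

Step 6. Anti selectivity may erode with an aromatic aldehyde, the silyloxy group may be lost by β-elimination from the propargyl/allenyl metal species, and the allenyl intermediate may lose its axial configuration. The fallback sets out from 8. Methyl chloroformate and pyridine should give the propargylic methyl carbonate F2. Copper-catalysed anti-SN2′ borylation (CuOt-Bu, Xantphos, B2pin2, THF, rt) should turn it into the isolable, configurationally stable (P)-allenylboronate F3. Heating F3 with aldehyde 2 in toluene should give the anti adduct through a closed chair transition state with the same net inversion, and the route is rejoined at 11.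

Step 14. The acid chloride may be deprotonated at C3 (ketene formation and oligomerisation), and the excess dienolate may attack the electrophilic pyranone ring. The fallback sets out from 20 and forms the carbon–carbon bond at the aldehyde oxidation level under Lewis acid. Dess–Martin oxidation should give aldehyde 21, isolated this time. A BF3·OEt2-mediated vinylogous Mukaiyama aldol addition at −78 °C with the silyl dienol ether F4 (made from 23 with LiN(SiMe3)2 and TMSCl) should give the δ-hydroxy dioxinone F5 as a mixture of carbinol epimers. A second Dess–Martin oxidation should converge both epimers on 26, where the route is rejoined.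

Further compounds

F1 | step 11 | methyl (4S,5R)-5-Ar-2-[(E)-4-Ar-but-3-en-1-yn-1-yl]-4-{[(tert-butyldimethylsilyl)oxy]methyl}-4,5-dihydrofuran-3-carboxylate | CC(C)(C)[Si](C)(C)OC[C@@H]1C(C(=O)OC)=C(C#C/C=C/c2ccc(O[Si](C)(C)C(C)(C)C)c(O[Si](C)(C)C(C)(C)C)c2)O[C@H]1c1ccc(O[Si](C)(C)C(C)(C)C)c(O[Si](C)(C)C(C)(C)C)c1
F2 | step 6 | (2R)-1-[(tert-butyldimethylsilyl)oxy]-4-(trimethylsilyl)but-3-yn-2-yl methyl carbonate | CC(C)(C)[Si](C)(C)OC[C@H](OC(=O)OC)C#C[Si](C)(C)C
F3 | step 6 | (P)-2-{4-[(tert-butyldimethylsilyl)oxy]-1-(trimethylsilyl)buta-1,2-dien-1-yl}-4,4,5,5-tetramethyl-1,3,2-dioxaborolane | [H]C(CO[Si](C)(C)C(C)(C)C)=[C@@]=C([Si](C)(C)C)B1OC(C)(C)C(C)(C)O1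
F4 | step 14 | 2,2-dimethyl-6-methylidene-4-[(trimethylsilyl)oxy]-6H-1,3-dioxine | C=C1C=C(O[Si](C)(C)C)OC(C)(C)O1
F5 | step 14 | 6-{2-hydroxy-2-[(2R,3S)-2-Ar-6-[(E)-2-Ar-ethenyl]-4-oxo-2,3-dihydro-4H-furo[3,2-c]pyran-3-yl]ethyl}-2,2-dimethyl-4H-1,3-dioxin-4-one (both carbinol epimers) | CC1(C)OC(=O)C=C(CC(O)[C@@H]2c3c(cc(/C=C/c4ccc(O[Si](C)(C)C(C)(C)C)c(O[Si](C)(C)C(C)(C)C)c4)oc3=O)O[C@H]2c2ccc(O[Si](C)(C)C(C)(C)C)c(O[Si](C)(C)C(C)(C)C)c2)O1
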